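(The numbers are those of an exercise; the result is computed.)

If a coupling partner is consumed both by a catalyst cycle and by itself, I asked how long it lasted in each flask.

    coupling partner + free catalyst → catalyst intermediate A (k1 = 55000 M⁻¹ h⁻¹)
    catalyst intermediate A ⇌ catalyst intermediate B (K2 = 1.4, k2 = 92 h⁻¹)
    substrate + catalyst intermediate B → catalyst intermediate C (k3 = 20000 M⁻¹ h⁻¹)
    catalyst intermediate C → catalyst intermediate D (k4 = 350 h⁻¹)
    catalyst intermediate D → free catalyst + target (k5 = 110 h⁻¹)
    2 coupling partner → self-condensation product (k6 = 12 M⁻¹ h⁻¹)

in all of them: coupling partner 1.05 equiv; free catalyst 0.5 mol%; time 2.5 h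
- Sunday's: substrate 20 mM
- Friday's: substrate 60 mM
- Wednesday's: substrate 200 mM

1. amount of target at the end, in percent of the substrate charged for Sunday's, Friday's, Wednesday's, in this order
2. the course of these numbers from the first flask to the last (rises all the way / rises, then falls / falls all the way / falls, then rises / hardly changes)

- two of one species on the left: rate k times its square, two consumed each time
- "hardly changes" means that all values lie within two and a half points (for a concentration: within two and a half percent of the largest)
- run time (Sunday's): 2.5 h

- **Rates at the charge:** I added the reciprocals of 92 h⁻¹, 350 h⁻¹ and 110 h⁻¹ and got a ceiling turnover frequency of 43.8 h⁻¹. In Wednesday's flask, the cycle could therefore use coupling partner at 43.8 mM h⁻¹ at most, while self-condensation at the charge took 24.2 times that.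
- **Substrate charge:** In Sunday's flask the same ratio was 2.42, so a larger charge favoured self-condensation. Within one flask, with the cycle at its ceiling, the ratio fell with the square of [coupling partner], so the comparison drifted towards the cycle.
- **Carried quantity:** I integrated the partner's loss, the ceiling rate plus 2k[coupling partner]², rounding the arctangent to 3/2. Wednesday's flask came out at 1.26 h: this is the partner window, the time a charge of coupling partner lasts under both consumers with the cycle at its ceiling.
- **Run time:** Wednesday's window closed before the run ended, and ceiling times window gave 27.7 %. Friday's window was 2.01 h, giving 44.0 %.
- **Sunday's flask:** Its window of 2.64 h outlasted the run, so I used the full cycle time at the charge concentrations. That gave 44.7 %, and with both reactants at 0.5 of their charge it gave 37.7 %, so I took the mean of the two, 41.2 %. My reckoning put Wednesday's flask lowest and Friday's highest, so the course I committed to was "rises, then falls".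
- **Forecast:** It gave 41.1 %, 46.4 % and 28.6 %, with the course "rises, then falls", on the ground “Treat the cycle as a steady state”. Its numbers differ from my 41.2 %, 44.0 % and 27.7 %, but its course is the same as mine.
- **Result:** The flasks gave 41.1 %, 45.3 % and 29.2 %, and the course was "rises, then falls".
- **What happened when:** In Wednesday's flask the cycle made target while coupling partner lasted, against a window of 1.26 h: 2.70 % of the partner's charge stood at 1.25 h and 0 % at 2.50 h, and target still stood at 29.2 % after 25.0 h. In Friday's flask, with a window of 2.01 h, coupling partner was down to 0.465 % of its charge at 2.50 h, while in Sunday's flask 21.3 % remained then and target reached 62.7 % after 25.0 h.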